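**Strategy.** The route rests on disconnecting the C7–C8 bond of the ten-membered carbocycle (ring A, C1–C10) where it meets the α-methylene-γ-lactone (ring B: O, C12, C11, C7, C6). The C8 carbinol next to C7 and the exocyclic C11=C13 methylene are the retron of an allylmetal–aldehyde addition. An intramolecular CrCl2-mediated allylation of a C8 aldehyde by a 3-(bromomethyl)butenolide closes ring A, creates C7 and C8 under control of C6, and moves the ring B olefin into the exocyclic position in one operation. The precursor is an open-chain (R)-butenolide carrying both trisubstituted olefins, the C2 stereocenter and a β,γ-unsaturated aldehyde. The 8S alcohol formed is inverted when the methacrylate is installed.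

Key step: step 15

Remark on numbering: germacrane numbering is used. Ring A is C1–C10 (acetate on C2, methacrylate on C8, hydroxymethyl C14 on C10, methyl C15 on C4); ring B is O–C12(=O)–C11(=C13)–C7–C6. TBS = tert-butyldimethylsilyl, PMB = 4-methoxybenzyl.

Assumption: (S)-TRIP and (R,R)-ProPhenol are taken to give the facial sense stated in steps 6 and 8; where the sense proves opposite, the mirror-image catalyst is used.

**Step 1**
Reactants: 1 (tributylstannyl)methanol
Product: 2 tributyl{[(4-methoxybenzyl)oxy]methyl}stannane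
Conditions: NaH, THF, 0 °C; PMBCl, Bu4NI (cat.), 0 °C to rt
Reagents that add atoms: 4-methoxybenzyl chloride, COc1ccc(CCl)cc1
Why: Williamson ether synthesis of the sodium alkoxide of 1 with the benzylic chloride should give the alkoxymethylstannane that serves as a hydroxymethyl anion equivalent for C14; no stereocenter is involved.

**Step 2**
Reactants: 3 tert-butyl(but-3-yn-1-yloxy)dimethylsilane
Product: 5 methyl 5-[(tert-butyldimethylsilyl)oxy]pent-2-ynoate, via lithium acetylide 4 (not isolated)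
Conditions: n-BuLi, THF, −78 °C; ClCO2Me, −78 to 0 °C
Reagents that add atoms: methyl chloroformate, COC(=O)Cl
Why: Deprotonation of the terminal alkyne and C-acylation of the lithium acetylide with a chloroformate is a standard entry to 2-ynoates and installs C2 as the ester carbon.

**Step 3**
Reactants: 5 methyl 5-[(tert-butyldimethylsilyl)oxy]pent-2-ynoate; 2 tributyl{[(4-methoxybenzyl)oxy]methyl}stannane
Product: 8 methyl (2E)-5-(TBSO)-3-[(PMBO)methyl]pent-2-enoate (ester cis to the CH2CH2OTBS arm), via alkoxymethyllithium 6 (not isolated), via lithium dialkylcuprate 7 (not isolated)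
Conditions: 2 (2.2 equiv), n-BuLi, THF, −78 °C; CuBr·SMe2 (1.1 equiv), −78 °C; then 5, −78 °C; NH4Cl/MeOH quench at −78 °C
Reagents that add atoms: none
Why: Tin–lithium exchange and cuprate formation are followed by syn-carbocupration of the ynoate (organocuprate conjugate addition) at −78 °C, where the alkenylcopper should not isomerize, so protonation places H cis to the new CH2OPMB group and the ester carbon (C2) cis to the C9 arm, which is the C1=C10 geometry of the target.

**Step 4**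
Reactants: 8 methyl (2E)-5-(TBSO)-3-[(PMBO)methyl]pent-2-enoate
Product: 9 (2E)-5-(TBSO)-3-[(PMBO)methyl]pent-2-en-1-ol
Conditions: i-Bu2AlH (2.5 equiv), CH2Cl2, −78 °C; aq. potassium sodium tartrate
Reagents that add atoms: none
Why: i-Bu2AlH reduces the conjugated ester to the allylic alcohol by 1,2-hydride delivery without touching the olefin geometry or the silyl and PMB ethers.

**Step 5**
Reactants: 9 (2E)-5-(TBSO)-3-[(PMBO)methyl]pent-2-en-1-ol
Product: 10 (2E)-5-(TBSO)-3-[(PMBO)methyl]pent-2-enal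
Conditions: MnO2 (activated, excess), CH2Cl2, rt
Reagents that add atoms: none
Why: MnO2 oxidizes the primary allylic alcohol chemoselectively to the enal under neutral heterogeneous conditions that should not isomerize the trisubstituted olefin.

**Step 6**
Reactants: 10 (2E)-5-(TBSO)-3-[(PMBO)methyl]pent-2-enal; 11 allenylboronic acid pinacol ester
Product: 13 (4S,5E)-8-(TBSO)-6-[(PMBO)methyl]oct-5-en-1-yn-4-ol, via pinacol borate ester 12 (not isolated)
Conditions: 11 (1.5 equiv), (S)-TRIP [(S)-3,3′-bis(2,4,6-triisopropylphenyl)-1,1′-binaphthyl-2,2′-diyl hydrogen phosphate, 10 mol %], 4 Å molecular sieves, toluene, 0 °C; aqueous work-up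
Reagents that add atoms: none
Why: Chiral phosphoric acid-catalysed allenylboration (asymmetric propargylation) proceeds through a closed six-membered SE2′ transition state in which the catalyst activates the boronate and shields one face of the aldehyde, so that addition to the Si face of 10 should set C2 as S (4S in 13).

**Step 7**
Reactants: 13 (4S,5E)-8-(TBSO)-6-[(PMBO)methyl]oct-5-en-1-yn-4-ol
Product: 14 (4S,5E)-4,8-bis(TBSO)-6-[(PMBO)methyl]oct-5-en-1-yne
Conditions: TBSCl, imidazole, DMF, rt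
Reagents that add atoms: tert-butyldimethylsilyl chloride, CC(C)(C)[Si](C)(C)Cl
Why: Standard silylation of the secondary allylic alcohol masks O2 for the hydride and organometallic steps that an acetate would not survive.

**Step 8**
Reactants: 14 (4S,5E)-4,8-bis(TBSO)-6-[(PMBO)methyl]oct-5-en-1-yne; 15 (E)-but-2-enal
Product: 17 (2E,4S,8S,9E)-8,12-bis(TBSO)-10-[(PMBO)methyl]dodeca-2,9-dien-5-yn-4-ol, via methylzinc acetylide 16 (not isolated)
Conditions: Me2Zn (3 equiv), (R,R)-ProPhenol (20 mol %), Ph3PO (40 mol %), toluene, 0 °C; then 15 (2 equiv, slow addition), 0 °C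
Reagents that add atoms: none
Why: Catalytic asymmetric alkynylation (zinc acetylide addition to an enal under ProPhenol control) should deliver the alkynyl group to the Re face of 15, setting the future C6 center (4S in 17) under catalyst control, independent of the remote C2 center.

**Step 9**
Reactants: 17 (2E,4S,8S,9E)-8,12-bis(TBSO)-10-[(PMBO)methyl]dodeca-2,9-dien-5-yn-4-ol
Product: 19 (2E,4S,5Z,8S,9E)-8,12-bis(TBSO)-6-iodo-10-[(PMBO)methyl]dodeca-2,5,9-trien-4-ol, via sodium alkenylalanate 18 (not isolated)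
Conditions: NaAlH2(OCH2CH2OCH3)2, THF, 0 °C to rt; EtOAc; then I2, THF, −78 °C
Reagents that add atoms: iodine, II
Why: Hydroxyl-directed trans-hydroalumination of the propargylic alcohol delivers hydride to C5 and aluminium to C4 within a five-membered alkoxyalanate, and iodinolysis with retention should give the (Z)-iodoalkene with iodine cis to C6.

**Step 10**
Reactants: 19 (2E,4S,5Z,8S,9E)-8,12-bis(TBSO)-6-iodo-10-[(PMBO)methyl]dodeca-2,5,9-trien-4-ol
Product: 20 (2E,4S,5E,8S,9E)-8,12-bis(TBSO)-10-[(PMBO)methyl]-6-methyldodeca-2,5,9-trien-4-ol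
Conditions: MeZnCl (3 equiv), Pd(PPh3)4 (5 mol %), THF, rt
Reagents that add atoms: methylzinc chloride, C[Zn]Cl
Why: Negishi cross-coupling replaces iodine by methyl with retention of olefin geometry, which fixes the E-configured C4=C5 olefin (C15 cis to C6, C3 trans).

**Step 11**
Reactants: 20 (2E,4S,5E,8S,9E)-8,12-bis(TBSO)-10-[(PMBO)methyl]-6-methyldodeca-2,5,9-trien-4-ol; 21 2-(bromomethyl)prop-2-enoic acid
Product: 22 (2E,4S,5E,8S,9E)-8,12-bis(TBSO)-10-[(PMBO)methyl]-6-methyldodeca-2,5,9-trien-4-yl 2-(bromomethyl)prop-2-enoate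
Conditions: DIC, DMAP (10 mol %), CH2Cl2, 0 °C
Reagents that add atoms: none
Why: Carbodiimide (Steglich) esterification acylates the only free hydroxyl under conditions mild enough for the allylic bromide and the doubly allylic carbinol, with no change at C6.

**Step 12**
Reactants: 22 (2E,4S,5E,8S,9E)-8,12-bis(TBSO)-10-[(PMBO)methyl]-6-methyldodeca-2,5,9-trien-4-yl 2-(bromomethyl)prop-2-enoate
Product: 23 (5R)-3-(bromomethyl)-5-{(1E,4S,5E)-4,8-bis(TBSO)-6-[(PMBO)methyl]-2-methylocta-1,5-dien-1-yl}furan-2(5H)-one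
Conditions: second-generation Hoveyda–Grubbs catalyst (10 mol %), toluene (0.005 M), 80 °C
Reagents that add atoms: none
Why: Ring-closing metathesis between the propenyl group and the 1,1-disubstituted acrylate forms the five-membered butenolide (ring B) with loss of propene, the only geometrically possible closure for the ruthenium alkylidene formed at C7, and should leave the C6 stereocenter and the allylic bromide untouched.

**Step 13**
Reactants: 23 (5R)-3-(bromomethyl)-5-{(1E,4S,5E)-4,8-bis(TBSO)-6-[(PMBO)methyl]-2-methylocta-1,5-dien-1-yl}furan-2(5H)-one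
Product: 24 (5R)-3-(bromomethyl)-5-{(1E,4S,5E)-4-(TBSO)-8-hydroxy-6-[(PMBO)methyl]-2-methylocta-1,5-dien-1-yl}furan-2(5H)-one
Conditions: HF·pyridine, pyridine, THF, 0 °C
Reagents that add atoms: none
Why: Buffered HF·pyridine cleaves the unhindered primary silyl ether much faster than the secondary allylic one, freeing O8 under conditions that should not deprotonate the acidic C6–H of the butenolide.

**Step 14**
Reactants: 24 (5R)-3-(bromomethyl)-5-{(1E,4S,5E)-4-(TBSO)-8-hydroxy-6-[(PMBO)methyl]-2-methylocta-1,5-dien-1-yl}furan-2(5H)-one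
Product: 25 (3E,5S,7E)-8-[(2R)-4-(bromomethyl)-5-oxo-2,5-dihydrofuran-2-yl]-5-(TBSO)-3-[(PMBO)methyl]-7-methylocta-3,7-dienal
Conditions: Dess–Martin periodinane, NaHCO3, CH2Cl2, 0 °C to rt; used at once
Reagents that add atoms: none
Why: Dess–Martin oxidation under bicarbonate buffering converts the homoallylic alcohol into the β,γ-unsaturated aldehyde without acid or base strong enough to move the C1=C10 olefin into conjugation or to epimerize C6.

**Step 15**
Reactants: 25 (3E,5S,7E)-8-[(2R)-4-(bromomethyl)-5-oxo-2,5-dihydrofuran-2-yl]-5-(TBSO)-3-[(PMBO)methyl]-7-methylocta-3,7-dienal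
Product: 27 (3aR,4S,6E,8S,10E,11aR)-8-(TBSO)-4-hydroxy-6-[(PMBO)methyl]-10-methyl-3-methylidene-3a,4,5,8,9,11a-hexahydrocyclodeca[b]furan-2(3H)-one, via allylchromium dichloride 26 (not isolated)
Conditions: CrCl2 (10 equiv), THF, rt, syringe-pump addition of 25 (final 0.003 M); aqueous work-up
Reagents that add atoms: none
Why: CrCl2 reduces the allylic C13–Br bond by two single-electron transfers to the allylchromium dichloride 26, whose γ-carbon C7 adds to the C8 aldehyde through a six-membered chair-like transition state (chromium bridging C13 and O8), shifting the ring B double bond from C7=C11 into the exocyclic C11=C13 position. The closest known reaction type is the Nozaki–Hiyama allylation of aldehydes with 3-(bromomethyl)furan-2(5H)-ones and with 2-(bromomethyl)acrylates, the latter also established for medium-ring closure. Ring A closes by a 10-exo-trig carbonyl addition (SE2′ with respect to the allyl unit) under high dilution. C7 is set by C6: the aldehyde arm should reach C7 on the face opposite to the C5 substituent, giving the trans-fused (6R,7R) lactone, because the cis alternative would eclipse the C5 and C8 arms across C6–C7 in a ring that already holds an E and a Z olefin. C8 is set by the transition state: ring B locks the allyl unit in the E-like geometry (C6 trans to C13) and C9 sits pseudo-equatorial, so H7 and H8 end up anti and the 8S alcohol should result, which is the epimer that step 16 inverts. The step needs γ- over α-attack (inherent to allylchromium reagents), cyclization over oligomerization (slow addition at high dilution) and survival of the C6 stereocenter and the β,γ-unsaturated aldehyde, both secured by the neutral, non-basic medium.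

**Step 16**
Reactants: 27 (3aR,4S,6E,8S,10E,11aR)-8-(TBSO)-4-hydroxy-6-[(PMBO)methyl]-10-methyl-3-methylidene-3a,4,5,8,9,11a-hexahydrocyclodeca[b]furan-2(3H)-one; 28 methacrylic acid
Product: 29 (3aR,4R,6E,8S,10E,11aR)-8-(TBSO)-6-[(PMBO)methyl]-10-methyl-3-methylidene-2-oxo-2,3,3a,4,5,8,9,11a-octahydrocyclodeca[b]furan-4-yl 2-methylprop-2-enoate
Conditions: PPh3, DIAD, toluene, 0 °C to rt
Reagents that add atoms: none
Why: Mitsunobu esterification activates the secondary 8S alcohol as an alkoxyphosphonium ion that methacrylate displaces by SN2 with inversion, giving the 8R ester of the target.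

**Step 17**
Reactants: 29 (3aR,4R,6E,8S,10E,11aR)-8-(TBSO)-6-[(PMBO)methyl]-10-methyl-3-methylidene-2-oxo-2,3,3a,4,5,8,9,11a-octahydrocyclodeca[b]furan-4-yl 2-methylprop-2-enoate
Product: 30 (3aR,4R,6E,8S,10E,11aR)-8-hydroxy-6-[(PMBO)methyl]-10-methyl-3-methylidene-2-oxo-2,3,3a,4,5,8,9,11a-octahydrocyclodeca[b]furan-4-yl 2-methylprop-2-enoate
Conditions: HF·pyridine, THF, 0 °C to rt
Reagents that add atoms: none
Why: Desilylation with HF·pyridine removes the remaining secondary silyl ether under mildly acidic conditions that should spare both esters, the α-methylene lactone and the PMB ether.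

**Step 18**
Reactants: 30 (3aR,4R,6E,8S,10E,11aR)-8-hydroxy-6-[(PMBO)methyl]-10-methyl-3-methylidene-2-oxo-2,3,3a,4,5,8,9,11a-octahydrocyclodeca[b]furan-4-yl 2-methylprop-2-enoate
Product: 31 (3aR,4R,6E,8S,10E,11aR)-8-(acetyloxy)-6-[(PMBO)methyl]-10-methyl-3-methylidene-2-oxo-2,3,3a,4,5,8,9,11a-octahydrocyclodeca[b]furan-4-yl 2-methylprop-2-enoate
Conditions: Ac2O, pyridine, DMAP (cat.), CH2Cl2, 0 °C
Reagents that add atoms: acetic anhydride, CC(=O)OC(C)=O
Why: DMAP-catalysed acetylation of the only free hydroxyl installs the C2 acetate with retention of configuration.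

**Step 19**
Reactants: 31 (3aR,4R,6E,8S,10E,11aR)-8-(acetyloxy)-6-[(PMBO)methyl]-10-methyl-3-methylidene-2-oxo-2,3,3a,4,5,8,9,11a-octahydrocyclodeca[b]furan-4-yl 2-methylprop-2-enoate
Product: 32 (3aR,4R,6E,8S,10E,11aR)-8-(acetyloxy)-6-(hydroxymethyl)-10-methyl-3-methylidene-2-oxo-2,3,3a,4,5,8,9,11a-octahydrocyclodeca[b]furan-4-yl 2-methylprop-2-enoate (CNP0138477.2)
Conditions: DDQ, CH2Cl2/pH 7 phosphate buffer, 0 °C
Reagents that add atoms: none
Why: DDQ removes the PMB ether by benzylic hydride abstraction and hydrolysis of the resulting oxocarbenium ion under buffered conditions compatible with the esters and the α-methylene lactone, releasing the C14 alcohol of the target.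

**Compound list**

1 | (tributylstannyl)methanol | OC[Sn](CCCC)(CCCC)CCCC | starting material
2 | tributyl{[(4-methoxybenzyl)oxy]methyl}stannane | COc1ccc(COC[Sn](CCCC)(CCCC)CCCC)cc1 | intermediate
3 | tert-butyl(but-3-yn-1-yloxy)dimethylsilane | C#CCCO[Si](C)(C)C(C)(C)C | starting material
4 | lithium acetylide of 3 | [Li]C#CCCO[Si](C)(C)C(C)(C)C | intermediate
5 | methyl 5-[(tert-butyldimethylsilyl)oxy]pent-2-ynoate | COC(=O)C#CCCO[Si](C)(C)C(C)(C)C | intermediate
6 | {[(4-methoxybenzyl)oxy]methyl}lithium | [Li]COCc1ccc(OC)cc1 | intermediate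
7 | lithium bis{[(4-methoxybenzyl)oxy]methyl}cuprate | [Li+].COc1ccc(COC[Cu-]COCc2ccc(OC)cc2)cc1 | intermediate
8 | methyl (2E)-5-(TBSO)-3-[(PMBO)methyl]pent-2-enoate | COC(=O)/C=C(\CCO[Si](C)(C)C(C)(C)C)COCc1ccc(OC)cc1 | intermediate
9 | (2E)-5-(TBSO)-3-[(PMBO)methyl]pent-2-en-1-ol | OC/C=C(\CCO[Si](C)(C)C(C)(C)C)COCc1ccc(OC)cc1 | intermediate
10 | (2E)-5-(TBSO)-3-[(PMBO)methyl]pent-2-enal | O=C/C=C(\CCO[Si](C)(C)C(C)(C)C)COCc1ccc(OC)cc1 | intermediate
11 | 4,4,5,5-tetramethyl-2-(propa-1,2-dien-1-yl)-1,3,2-dioxaborolane (allenylboronic acid pinacol ester) | C=C=CB1OC(C)(C)C(C)(C)O1 | starting material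
12 | pinacol borate ester of 13 | C#CC[C@H](OB1OC(C)(C)C(C)(C)O1)/C=C(\CCO[Si](C)(C)C(C)(C)C)COCc1ccc(OC)cc1 | intermediate
13 | (4S,5E)-8-(TBSO)-6-[(PMBO)methyl]oct-5-en-1-yn-4-ol | C#CC[C@H](O)/C=C(\CCO[Si](C)(C)C(C)(C)C)COCc1ccc(OC)cc1 | intermediate
14 | (4S,5E)-4,8-bis(TBSO)-6-[(PMBO)methyl]oct-5-en-1-yne | C#CC[C@H](O[Si](C)(C)C(C)(C)C)/C=C(\CCO[Si](C)(C)C(C)(C)C)COCc1ccc(OC)cc1 | intermediate
15 | (E)-but-2-enal (crotonaldehyde) | C/C=C/C=O | starting material
16 | methylzinc acetylide of 14 | C[Zn]C#CC[C@H](O[Si](C)(C)C(C)(C)C)/C=C(\CCO[Si](C)(C)C(C)(C)C)COCc1ccc(OC)cc1 | intermediate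
17 | (2E,4S,8S,9E)-8,12-bis(TBSO)-10-[(PMBO)methyl]dodeca-2,9-dien-5-yn-4-ol | C/C=C/[C@H](O)C#CC[C@H](O[Si](C)(C)C(C)(C)C)/C=C(\CCO[Si](C)(C)C(C)(C)C)COCc1ccc(OC)cc1 | intermediate
18 | sodium alkenylalanate (five-membered C4–Al–O6 chelate) from 17 | [Na+].COCCO[Al-]1(OCCOC)O[C@@H](/C=C/C)C=C1C[C@H](O[Si](C)(C)C(C)(C)C)/C=C(\CCO[Si](C)(C)C(C)(C)C)COCc1ccc(OC)cc1 | intermediate
19 | (2E,4S,5Z,8S,9E)-8,12-bis(TBSO)-6-iodo-10-[(PMBO)methyl]dodeca-2,5,9-trien-4-ol | C/C=C/[C@H](O)/C=C(\I)C[C@H](O[Si](C)(C)C(C)(C)C)/C=C(\CCO[Si](C)(C)C(C)(C)C)COCc1ccc(OC)cc1 | intermediate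
20 | (2E,4S,5E,8S,9E)-8,12-bis(TBSO)-10-[(PMBO)methyl]-6-methyldodeca-2,5,9-trien-4-ol | C/C=C/[C@H](O)/C=C(\C)C[C@H](O[Si](C)(C)C(C)(C)C)/C=C(\CCO[Si](C)(C)C(C)(C)C)COCc1ccc(OC)cc1 | intermediate
21 | 2-(bromomethyl)prop-2-enoic acid | OC(=O)C(=C)CBr | starting material
22 | (2E,4S,5E,8S,9E)-8,12-bis(TBSO)-10-[(PMBO)methyl]-6-methyldodeca-2,5,9-trien-4-yl 2-(bromomethyl)prop-2-enoate | C/C=C/[C@H](OC(=O)C(=C)CBr)/C=C(\C)C[C@H](O[Si](C)(C)C(C)(C)C)/C=C(\CCO[Si](C)(C)C(C)(C)C)COCc1ccc(OC)cc1 | intermediate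
23 | (5R)-3-(bromomethyl)-5-{(1E,4S,5E)-4,8-bis(TBSO)-6-[(PMBO)methyl]-2-methylocta-1,5-dien-1-yl}furan-2(5H)-one | O=C1O[C@H](/C=C(\C)C[C@H](O[Si](C)(C)C(C)(C)C)/C=C(\CCO[Si](C)(C)C(C)(C)C)COCc2ccc(OC)cc2)C=C1CBr | intermediate
24 | (5R)-3-(bromomethyl)-5-{(1E,4S,5E)-4-(TBSO)-8-hydroxy-6-[(PMBO)methyl]-2-methylocta-1,5-dien-1-yl}furan-2(5H)-one | O=C1O[C@H](/C=C(\C)C[C@H](O[Si](C)(C)C(C)(C)C)/C=C(\CCO)COCc2ccc(OC)cc2)C=C1CBr | intermediate
25 | (3E,5S,7E)-8-[(2R)-4-(bromomethyl)-5-oxo-2,5-dihydrofuran-2-yl]-5-(TBSO)-3-[(PMBO)methyl]-7-methylocta-3,7-dienal | O=C1O[C@H](/C=C(\C)C[C@H](O[Si](C)(C)C(C)(C)C)/C=C(\CC=O)COCc2ccc(OC)cc2)C=C1CBr | intermediate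
26 | allylchromium dichloride from 25 (CrCl2 on C13) | O=C1O[C@H](/C=C(\C)C[C@H](O[Si](C)(C)C(C)(C)C)/C=C(\CC=O)COCc2ccc(OC)cc2)C=C1C[Cr](Cl)Cl | intermediate
27 | (3aR,4S,6E,8S,10E,11aR)-8-(TBSO)-4-hydroxy-6-[(PMBO)methyl]-10-methyl-3-methylidene-3a,4,5,8,9,11a-hexahydrocyclodeca[b]furan-2(3H)-one | O[C@H]1C/C(COCc3ccc(OC)cc3)=C\[C@@H](O[Si](C)(C)C(C)(C)C)C/C(C)=C/[C@H]2OC(=O)C(=C)[C@@H]21 | intermediate
28 | methacrylic acid | CC(=C)C(=O)O | starting material
29 | (3aR,4R,6E,8S,10E,11aR)-8-(TBSO)-6-[(PMBO)methyl]-10-methyl-3-methylidene-2-oxo-2,3,3a,4,5,8,9,11a-octahydrocyclodeca[b]furan-4-yl 2-methylprop-2-enoate | C=C(C)C(=O)O[C@@H]1C/C(COCc3ccc(OC)cc3)=C\[C@@H](O[Si](C)(C)C(C)(C)C)C/C(C)=C/[C@H]2OC(=O)C(=C)[C@@H]21 | intermediate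
30 | (3aR,4R,6E,8S,10E,11aR)-8-hydroxy-6-[(PMBO)methyl]-10-methyl-3-methylidene-2-oxo-2,3,3a,4,5,8,9,11a-octahydrocyclodeca[b]furan-4-yl 2-methylprop-2-enoate | C=C(C)C(=O)O[C@@H]1C/C(COCc3ccc(OC)cc3)=C\[C@@H](O)C/C(C)=C/[C@H]2OC(=O)C(=C)[C@@H]21 | intermediate
31 | (3aR,4R,6E,8S,10E,11aR)-8-(acetyloxy)-6-[(PMBO)methyl]-10-methyl-3-methylidene-2-oxo-2,3,3a,4,5,8,9,11a-octahydrocyclodeca[b]furan-4-yl 2-methylprop-2-enoate | C=C(C)C(=O)O[C@@H]1C/C(COCc3ccc(OC)cc3)=C\[C@@H](OC(C)=O)C/C(C)=C/[C@H]2OC(=O)C(=C)[C@@H]21 | intermediate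
32 | (3aR,4R,6E,8S,10E,11aR)-8-(acetyloxy)-6-(hydroxymethyl)-10-methyl-3-methylidene-2-oxo-2,3,3a,4,5,8,9,11a-octahydrocyclodeca[b]furan-4-yl 2-methylprop-2-enoate | C=C(C)C(=O)O[C@@H]1C/C(CO)=C\[C@@H](OC(C)=O)C/C(C)=C/[C@H]2OC(=O)C(=C)[C@@H]21 | target

**Step count and risks**

Total step count: 19 (steps 2–19 in the main line, step 1 for reagent 2).
Longest linear sequence: 18 steps (from 3 to 32).

Steps most likely to fail:

1. Step 15 (macrocyclization). Intermolecular allylation may outrun ring closure, the allylchromium may be protonated before it reaches the aldehyde, or the aldehyde arm may close on the C5 face of ring B and give the cis-fused lactone. The fallback sets out from 25 and replaces the chromium reagent by an isolable allylstannane. Sn2Bu6 with catalytic Pd(PPh3)4 in THF should convert the allylic bromide into the allylstannane aldehyde F1. BF3·OEt2 in CH2Cl2 at −78 °C under high dilution should then close ring A through an open transition state without any heterogeneous reductant. That transition state is expected to give the 8R alcohol, the macrocyclic 8-epimer of 27, F2. Acylation of F2 with methacrylic anhydride and DMAP returns to the route at 29; if 27 forms instead, step 16 applies unchanged.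

2. Step 16 (Mitsunobu inversion). The activated homoallylic alcohol may eliminate toward a C7=C8 or C8=C9 olefin, the ester may form with retention through an acyloxyphosphonium path, or PPh3 may add to the α-methylene lactone. The fallback sets out from 27: chloromethanesulfonyl chloride and pyridine in CH2Cl2 at 0 °C should give the chloromethanesulfonate F3. SN2 displacement with caesium methacrylate and 18-crown-6 in toluene comes back at 29.

3. Step 12 (ring-closing metathesis). Closure onto the hindered, electron-poor bromomethyl acrylate may be slow, and the allylic bromide may consume the ruthenium catalyst. The fallback sets out from 20 and carries a halide-free acrylate through the metathesis. Esterification with 2-{[(triethylsilyl)oxy]methyl}prop-2-enoic acid (DIC, DMAP) should give the silyloxymethyl acrylate ester F4. Metathesis under the conditions of step 12 should give the silyloxymethyl butenolide F5. PPTS in MeOH at 0 °C should cleave the triethylsilyl ether selectively to the hydroxymethyl butenolide F6. An Appel reaction (CBr4, PPh3, CH2Cl2, 0 °C) comes back at 23.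

**Further compounds**

F1 | step 15 | (3E,5S,7E)-5-(TBSO)-3-[(PMBO)methyl]-7-methyl-8-{(2R)-5-oxo-4-[(tributylstannyl)methyl]-2,5-dihydrofuran-2-yl}octa-3,7-dienal | O=C1O[C@H](/C=C(\C)C[C@H](O[Si](C)(C)C(C)(C)C)/C=C(\CC=O)COCc2ccc(OC)cc2)C=C1C[Sn](CCCC)(CCCC)CCCC
F2 | step 15 | (3aR,4R,6E,8S,10E,11aR)-8-(TBSO)-4-hydroxy-6-[(PMBO)methyl]-10-methyl-3-methylidene-3a,4,5,8,9,11a-hexahydrocyclodeca[b]furan-2(3H)-one | O[C@@H]1C/C(COCc3ccc(OC)cc3)=C\[C@@H](O[Si](C)(C)C(C)(C)C)C/C(C)=C/[C@H]2OC(=O)C(=C)[C@@H]21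
F3 | step 16 | (3aS,4S,6E,8S,10E,11aR)-8-(TBSO)-6-[(PMBO)methyl]-10-methyl-3-methylidene-2-oxo-2,3,3a,4,5,8,9,11a-octahydrocyclodeca[b]furan-4-yl chloromethanesulfonate | O=S(=O)(CCl)O[C@H]1C/C(COCc3ccc(OC)cc3)=C\[C@@H](O[Si](C)(C)C(C)(C)C)C/C(C)=C/[C@H]2OC(=O)C(=C)[C@@H]21
F4 | step 12 | (2E,4S,5E,8S,9E)-8,12-bis(TBSO)-10-[(PMBO)methyl]-6-methyldodeca-2,5,9-trien-4-yl 2-{[(triethylsilyl)oxy]methyl}prop-2-enoate | C/C=C/[C@H](OC(=O)C(=C)CO[Si](CC)(CC)CC)/C=C(\C)C[C@H](O[Si](C)(C)C(C)(C)C)/C=C(\CCO[Si](C)(C)C(C)(C)C)COCc1ccc(OC)cc1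
F5 | step 12 | (5R)-5-{(1E,4S,5E)-4,8-bis(TBSO)-6-[(PMBO)methyl]-2-methylocta-1,5-dien-1-yl}-3-{[(triethylsilyl)oxy]methyl}furan-2(5H)-one | O=C1O[C@H](/C=C(\C)C[C@H](O[Si](C)(C)C(C)(C)C)/C=C(\CCO[Si](C)(C)C(C)(C)C)COCc2ccc(OC)cc2)C=C1CO[Si](CC)(CC)CC
F6 | step 12 | (5R)-5-{(1E,4S,5E)-4,8-bis(TBSO)-6-[(PMBO)methyl]-2-methylocta-1,5-dien-1-yl}-3-(hydroxymethyl)furan-2(5H)-one | O=C1O[C@H](/C=C(\C)C[C@H](O[Si](C)(C)C(C)(C)C)/C=C(\CCO[Si](C)(C)C(C)(C)C)COCc2ccc(OC)cc2)C=C1CO
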